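**Assumption:** the target has no stereocentre and no stereogenic axis, so it is achiral and is its own "single enantiomer"; no stereocontrol is needed. 2,4-Dihydroxy-3,6-dimethylbenzoic acid is taken as a catalogue compound.

## Retrosynthetic overview

1. Target 10 ← benzyl ester 9 by hydrogenolysis (last step).
2. Key disconnection: the aryl–C(=O) bond of the depside carbonyl. Ring A aryl iodide 4 (electrophilic carbon) is joined to ring B aryl formate 7, which acts as an aryloxycarbonyl anion equivalent (its formyl carbon is normally electrophilic), under palladium catalysis. This one C–C bond brings in the carboxyl carbon and unites both halves.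
3. 4 ← 3,5-dimethoxytoluene 1 by directed ortho-lithiation/hydroxymethylation, then iodination.
4. 7 ← 2,4-dihydroxy-3,6-dimethylbenzoic acid 5 by benzylation, then 4-O-formylation.
5. No ring is formed: ring A and ring B are both bought as intact benzene rings.

## Route

**Step 1**
Reactants: 1 3,5-dimethoxytoluene
Product: 3 (2,6-dimethoxy-4-methylphenyl)methanol, via (2,6-dimethoxy-4-methylphenyl)lithium 2 (not isolated)
Conditions: n-BuLi (1.1 equiv), TMEDA (1.1 equiv), THF, 0 °C to rt, 2 h; then dry paraformaldehyde (3 equiv), −78 °C to rt; H2O quench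
Reagents that add atoms: formaldehyde (from paraformaldehyde), C=O
Why: The two methoxy groups jointly direct lithiation to the ring carbon between them (directed ortho-metalation) and the aryllithium adds to formaldehyde (1,2-addition) to give the primary benzylic alcohol; no stereocentre arises.

**Step 2**
Reactants: 3 (2,6-dimethoxy-4-methylphenyl)methanol
Product: 4 (3-iodo-2,6-dimethoxy-4-methylphenyl)methanol
Conditions: N-iodosuccinimide (1.05 equiv), MeCN, 0 °C to rt, dark
Reagents that add atoms: N-iodosuccinimide, O=C1CCC(=O)N1I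
Why: Electrophilic aromatic iodination under neutral conditions: the two free ring positions are equivalent and each is ortho to one methoxy and para to the other, so one mono-iodide forms without acid that would ionise the electron-rich benzylic alcohol.

**Step 3**
Reactants: 5 2,4-dihydroxy-3,6-dimethylbenzoic acid
Product: 6 benzyl 2,4-dihydroxy-3,6-dimethylbenzoate
Conditions: BnBr (1.05 equiv), KHCO3 (1.2 equiv), DMF, rt to 40 °C
Reagents that add atoms: benzyl bromide, BrCc1ccccc1
Why: Carboxylate O-alkylation (SN2 benzylation) with bicarbonate as base, which deprotonates only the carboxylic acid and leaves both phenols free.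

**Step 4**
Reactants: 6 benzyl 2,4-dihydroxy-3,6-dimethylbenzoate
Product: 7 benzyl 4-(formyloxy)-2-hydroxy-3,6-dimethylbenzoate
Conditions: HCO2H/Ac2O premixed (55 °C, 1 h, then cooled; 1.5 equiv of mixed anhydride), NaOAc (0.2 equiv), THF, 0 °C to rt
Reagents that add atoms: acetic formic anhydride, CC(=O)OC=O (made in the flask from formic acid, O=CO, and acetic anhydride, CC(=O)OC(C)=O)
Why: O-Formylation (acyl transfer from the mixed anhydride, whose formyl carbonyl is the more electrophilic) occurs at the free 4-hydroxyl because the 2-hydroxyl is hydrogen-bonded to the ester carbonyl and flanked on both sides.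

**Step 5 (key step)**
Reactants: 4 (3-iodo-2,6-dimethoxy-4-methylphenyl)methanol; 7 benzyl 4-(formyloxy)-2-hydroxy-3,6-dimethylbenzoate
Product: 9 benzyl 4-{[3-(hydroxymethyl)-2,4-dimethoxy-6-methylbenzoyl]oxy}-2-hydroxy-3,6-dimethylbenzoate, via benzyl 2,4-dihydroxy-3,6-dimethylbenzoate 6 (not isolated), via carbon monoxide 8 (not isolated)
Conditions: Pd(OAc)2 (5 mol %), Xantphos (7.5 mol %), NEt3 (2.5 equiv), 7 (1.6 equiv), degassed toluene/MeCN, sealed tube, 70 °C, 12 h
Reagents that add atoms: none
Why: Palladium-catalysed aryloxycarbonylation of an aryl iodide with an aryl formate: formate 7 serves as an aryloxycarbonyl anion (acyl anion) equivalent that NEt3 unmasks as carbon monoxide 8 plus the 4-phenoxide of 6, and after oxidative addition of zerovalent palladium into the C–I bond of 4, CO insertion and acyl transfer to that phenoxide join two carbons that are both normally electrophilic (the C–I carbon and the formyl carbon), while the phenoxide outcompetes the neutral benzylic alcohol and the hydrogen-bonded 2-hydroxyl.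

**Step 6**
Reactants: 9 benzyl 4-{[3-(hydroxymethyl)-2,4-dimethoxy-6-methylbenzoyl]oxy}-2-hydroxy-3,6-dimethylbenzoate
Product: 10 4-{[3-(hydroxymethyl)-2,4-dimethoxy-6-methylbenzoyl]oxy}-2-hydroxy-3,6-dimethylbenzoic acid
Conditions: H2 (1 atm), 10% Pd/C, EtOAc, rt, stopped at full conversion of 9
Reagents that add atoms: none
Why: Catalytic hydrogenolysis of the benzyl ester C–O bond over Pd/C in neutral ethyl acetate is much faster than hydrogenolysis of the benzylic C–OH bond of ring A, and the aryl ester and ethers are inert, so the free acid is released without acid or base.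

## Compound list

1 | 3,5-dimethoxytoluene (1,3-dimethoxy-5-methylbenzene) | COc1cc(C)cc(OC)c1 | starting material
2 | (2,6-dimethoxy-4-methylphenyl)lithium | [Li]c1c(OC)cc(C)cc1OC | intermediate
3 | (2,6-dimethoxy-4-methylphenyl)methanol | COc1cc(C)cc(OC)c1CO | intermediate
4 | (3-iodo-2,6-dimethoxy-4-methylphenyl)methanol | COc1cc(C)c(I)c(OC)c1CO | intermediate
5 | 2,4-dihydroxy-3,6-dimethylbenzoic acid | Cc1cc(O)c(C)c(O)c1C(=O)O | starting material
6 | benzyl 2,4-dihydroxy-3,6-dimethylbenzoate | Cc1cc(O)c(C)c(O)c1C(=O)OCc1ccccc1 | intermediate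
7 | benzyl 4-(formyloxy)-2-hydroxy-3,6-dimethylbenzoate | Cc1cc(OC=O)c(C)c(O)c1C(=O)OCc1ccccc1 | intermediate
8 | carbon monoxide | [C-]#[O+] | intermediate
9 | benzyl 4-{[3-(hydroxymethyl)-2,4-dimethoxy-6-methylbenzoyl]oxy}-2-hydroxy-3,6-dimethylbenzoate | COc1cc(C)c(C(=O)Oc2cc(C)c(C(=O)OCc3ccccc3)c(O)c2C)c(OC)c1CO | intermediate
10 | 4-{[3-(hydroxymethyl)-2,4-dimethoxy-6-methylbenzoyl]oxy}-2-hydroxy-3,6-dimethylbenzoic acid | COc1cc(C)c(C(=O)Oc2cc(C)c(C(=O)O)c(O)c2C)c(OC)c1CO | target

## Step count and risks

Total steps: 6. Longest linear sequence: 4 steps (1 → 3 → 4 → 9 → 10, or 5 → 6 → 7 → 9 → 10).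

**Step 5 (highest risk).** The aryl iodide carries two ortho substituents, which slows CO insertion and acyl transfer. The free benzylic alcohol of 4 can also compete as a nucleophile or be formylated by 7. The fallback sets out from 4 and comes back at 9. Silylation (TBSCl, imidazole, DMF) gives tert-butyl[(3-iodo-2,6-dimethoxy-4-methylphenyl)methoxy]dimethylsilane F1. Iodine–magnesium exchange (iPrMgCl·LiCl, THF, −15 °C to 0 °C) gives [3-({[tert-butyl(dimethyl)silyl]oxy}methyl)-2,4-dimethoxy-6-methylphenyl]magnesium chloride F2. Quenching F2 with CO2 and working up at pH 4 gives 3-({[tert-butyl(dimethyl)silyl]oxy}methyl)-2,4-dimethoxy-6-methylbenzoic acid F3. Classical depside esterification of F3 with phenol 6 (DCC, toluene/CH2Cl2, rt) gives benzyl 4-{[3-({[tert-butyl(dimethyl)silyl]oxy}methyl)-2,4-dimethoxy-6-methylbenzoyl]oxy}-2-hydroxy-3,6-dimethylbenzoate F4. HF·pyridine in THF at 0 °C then removes the silyl group and returns to 9.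

**Step 4.** The aryl formate 7 is hydrolytically labile and may not survive isolation, or formylation may not stop cleanly at the 4-hydroxyl. The fallback sets out from 6 (with 4) and comes back at 9. Compound 7 is left out, and 4 and phenol 6 are combined in a three-component carbonylation under carbon monoxide 8 from a balloon (Pd(OAc)2, Xantphos, NEt3, toluene, 70 °C), with the phenol itself as the nucleophile. This fallback makes no new compound (F0).

**Step 2.** Traces of acid can ionise the doubly ortho-methoxylated benzylic alcohol, and ipso attack with loss of formaldehyde is possible. The fallback sets out from 1 and comes back at 4. Aryllithium 2, made as in step 1, is quenched with DMF to give lithium (2,6-dimethoxy-4-methylphenyl)(dimethylamino)methanolate F5, which collapses on aqueous work-up to 2,6-dimethoxy-4-methylbenzaldehyde F6. The robust aldehyde is iodinated (N-iodosuccinimide, cat. TFA, MeCN) to 3-iodo-2,6-dimethoxy-4-methylbenzaldehyde F7. Reduction with NaBH4 in MeOH at 0 °C gives 4.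

## Further compounds

F1 | step 5 | tert-butyl[(3-iodo-2,6-dimethoxy-4-methylphenyl)methoxy]dimethylsilane | COc1cc(C)c(I)c(OC)c1CO[Si](C)(C)C(C)(C)C
F2 | step 5 | [3-({[tert-butyl(dimethyl)silyl]oxy}methyl)-2,4-dimethoxy-6-methylphenyl]magnesium chloride | COc1cc(C)c([Mg]Cl)c(OC)c1CO[Si](C)(C)C(C)(C)C
F3 | step 5 | 3-({[tert-butyl(dimethyl)silyl]oxy}methyl)-2,4-dimethoxy-6-methylbenzoic acid | COc1cc(C)c(C(=O)O)c(OC)c1CO[Si](C)(C)C(C)(C)C
F4 | step 5 | benzyl 4-{[3-({[tert-butyl(dimethyl)silyl]oxy}methyl)-2,4-dimethoxy-6-methylbenzoyl]oxy}-2-hydroxy-3,6-dimethylbenzoate | COc1cc(C)c(C(=O)Oc2cc(C)c(C(=O)OCc3ccccc3)c(O)c2C)c(OC)c1CO[Si](C)(C)C(C)(C)C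
F0 | step 4 | none | none
F5 | step 2 | lithium (2,6-dimethoxy-4-methylphenyl)(dimethylamino)methanolate | COc1cc(C)cc(OC)c1C([O-])N(C)C.[Li+]
F6 | step 2 | 2,6-dimethoxy-4-methylbenzaldehyde | COc1cc(C)cc(OC)c1C=O
F7 | step 2 | 3-iodo-2,6-dimethoxy-4-methylbenzaldehyde | COc1cc(C)c(I)c(OC)c1C=O
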